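**Retrosynthetic overview**

1. The target is catechin-(4α→8)-epicatechin-(4β→6)-catechin. The upper and middle units come from (+)-catechin and (−)-epicatechin; the lower catechin is built last, on the assembled skeleton.
2. Feature used: in the lower unit, C3–C4 joins the carbinol carbon to a benzylic CH2 on C4a of a phloroglucinol ring whose interflavan carbon C6 lies between O5 and O7 and para to O1, so that C4a and C8 are equivalent. This ring can therefore be attached as an open 2-allyl-3,5-dibenzyloxyphenol unit and the pyran ring closed afterwards from O1 and C4a, which gives the 4→6 connectivity by construction.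
3. Key disconnections: C3=C4 of the lower pyran ring (ring-closing metathesis, then anti-hydroboration for the 2,3-trans 3-OH); O1–C2 (Ir-catalysed allylic etherification, sets C2); C4(middle)–C6(lower) and C4(upper)–C8(middle) (Friedel–Crafts condensations with orthogonal O and S leaving groups).
4. Ring order: the six rings of the upper and middle units from the chiral pool, then the lower benzo ring, then the lower catechol ring (brought in with the ether), and the lower pyran ring last.
5. Temporary atoms, all removed again: the C8 bromine cap and benzyl ethers (hydrogenolysis), the silyl group on O1, the arylsulfanyl leaving group, and the alkene carbons lost as propene.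

Key step: step 18

Remark: both interflavan bonds are 3,4-trans; α/β is used for C4 substituents (β = opposite to the 2-aryl group), and interflavan rotamers are not stereoisomers that need control.

**Route**

Step 1
Reactants: 1 (+)-catechin
Product: 2 5,7,3',4'-tetra-O-benzyl-(+)-catechin
Conditions: BnBr (4.4 equiv), K2CO3, DMF, 0 °C → rt
Reagents that add atoms: benzyl bromide BrCc1ccccc1
Why: Williamson etherification of the four phenols, which are far more acidic than the secondary 3-OH, so no stereocentre is touched.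

Step 2
Reactants: 2 5,7,3',4'-tetra-O-benzyl-(+)-catechin
Product: 3 8-bromo-5,7,3',4'-tetra-O-benzylcatechin
Conditions: NBS (1.05 equiv), CH2Cl2, −78 °C → rt
Reagents that add atoms: N-bromosuccinimide O=C1CCC(=O)N1Br
Why: Electrophilic aromatic bromination at C8, the more accessible position of the benzo ring (flanked by the ring oxygen and one benzyloxy group), which installs a cap that later keeps this ring from acting as a nucleophile.

Step 3
Reactants: 3 8-bromo-5,7,3',4'-tetra-O-benzylcatechin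
Product: 4 8-bromo-5,7,3',4'-tetra-O-benzyl-4β-(2-ethoxyethoxy)catechin (2,3-trans, 3,4-cis)
Conditions: DDQ (2 equiv), 2-ethoxyethanol (5 equiv), CH2Cl2, rt
Reagents that add atoms: 2-ethoxyethanol CCOCCO
Why: Benzylic oxidation by hydride abstraction at C4 (cation stabilised by the 5,7-dioxygenated ring) and capture by the alcohol anti to the 2-aryl group; the C4 configuration is immaterial because the centre is ionised again in step 7.

Step 4
Reactants: 5 (−)-epicatechin
Product: 6 5,7,3',4'-tetra-O-benzyl-(−)-epicatechin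
Conditions: BnBr (4.4 equiv), K2CO3, DMF, 0 °C → rt
Reagents that add atoms: benzyl bromide BrCc1ccccc1
Why: Williamson etherification of the four phenols with the secondary alcohol left free, as in step 1.

Step 5
Reactants: 6 5,7,3',4'-tetra-O-benzyl-(−)-epicatechin
Product: 7 5,7,3',4'-tetra-O-benzyl-4β-(2-ethoxyethoxy)epicatechin (2,3-cis, 3,4-trans)
Conditions: DDQ (2 equiv), 2-ethoxyethanol (5 equiv), CH2Cl2, rt
Reagents that add atoms: 2-ethoxyethanol CCOCCO
Why: DDQ benzylic oxidation at C4 with capture of the cation by the alcohol on the β face, anti to both the 2-aryl group and the axial 3-OH.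

Step 6
Reactants: 7 5,7,3',4'-tetra-O-benzyl-4β-(2-ethoxyethoxy)epicatechin
Product: 8 5,7,3',4'-tetra-O-benzyl-4β-[(2,6-dimethylphenyl)sulfanyl]epicatechin
Conditions: 2,6-Me2C6H3SH (3 equiv), BF3·OEt2 (1 equiv), CH2Cl2, −78 → −20 °C
Reagents that add atoms: 2,6-dimethylbenzenethiol Cc1cccc(C)c1S
Why: Lewis-acid SN1 exchange at C4 (thiolysis type) in which the thiol adds to the cation from the β face, trans to the 3-OH, giving a hindered aryl thioether that a hard Lewis acid should not ionise in step 7.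

Step 7
Reactants: 4 8-bromo-5,7,3',4'-tetra-O-benzyl-4β-(2-ethoxyethoxy)catechin; 8 5,7,3',4'-tetra-O-benzyl-4β-[(2,6-dimethylphenyl)sulfanyl]epicatechin (3 equiv)
Product: 9 [8-bromo-5,7,3',4'-tetra-O-benzylcatechin]-(4α→8)-[5,7,3',4'-tetra-O-benzyl-4β-(2,6-dimethylphenylsulfanyl)epicatechin]
Conditions: BF3·OEt2 (1 equiv), 4 Å MS, CH2Cl2, −78 → −30 °C
Reagents that add atoms: none
Why: Friedel–Crafts condensation of the C4 cation of 4 with C8 of 8, where attack anti to the 3-OH of the 2,3-trans unit should set the 4α (3,4-trans) centre, the bromine cap prevents self-condensation of 4 and the C–S bond of 8 stays intact.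

Step 8
Reactants: 10 3,5-bis(benzyloxy)phenol
Product: 11 1-(allyloxy)-3,5-bis(benzyloxy)benzene
Conditions: allyl bromide (1.5 equiv), K2CO3, acetone, reflux
Reagents that add atoms: allyl bromide C=CCBr
Why: Williamson etherification of the single free phenol.

Step 9
Reactants: 11 1-(allyloxy)-3,5-bis(benzyloxy)benzene
Product: 13 2-allyl-3,5-bis(benzyloxy)phenol, via ortho-allyl cyclohexadienone 12 (not isolated)
Conditions: PhNEt2, 190 °C
Reagents that add atoms: none
Why: Aromatic Claisen rearrangement ([3,3]-sigmatropic shift, then tautomerisation) to one of the two equivalent ortho positions, which places the future C4 carbon chain on the future C4a without a regiochemical choice.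

Step 10
Reactants: 13 2-allyl-3,5-bis(benzyloxy)phenol
Product: 14 [2-allyl-3,5-bis(benzyloxy)phenoxy]triisopropylsilane
Conditions: i-Pr3SiCl (1.3 equiv), imidazole (3 equiv), DMF, rt → 40 °C
Reagents that add atoms: chlorotriisopropylsilane CC(C)[Si](Cl)(C(C)C)C(C)C
Why: Silylation of the phenol to give a bulky silyl ether that the neighbouring allyl group forces over the remaining ortho position (C6).

Step 11
Reactants: 9 [8-bromo-5,7,3',4'-tetra-O-benzylcatechin]-(4α→8)-[5,7,3',4'-tetra-O-benzyl-4β-(2,6-dimethylphenylsulfanyl)epicatechin]; 14 [2-allyl-3,5-bis(benzyloxy)phenoxy]triisopropylsilane (5 equiv, excess recovered)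
Product: 15 [8-bromo-5,7,3',4'-tetra-O-benzylcatechin]-(4α→8)-[5,7,3',4'-tetra-O-benzylepicatechin] carrying at C4 of the epicatechin unit (4β) a 3-allyl-2,6-bis(benzyloxy)-4-(triisopropylsilyloxy)phenyl group
Conditions: AgOTf (AgO3SCF3, 2.5 equiv), 2,6-di-tert-butyl-4-methylpyridine (3 equiv), 4 Å MS, CH2Cl2, −40 → 0 °C, dark
Reagents that add atoms: none
Why: Thiophilic silver activation of the C4 sulfide gives the C4 cation, which undergoes Friedel–Crafts attack by 14 at its position between the two benzyloxy groups (para to the silyloxy group, the other free position being shielded by the locked silyl group) on the β face, anti to the 3-OH and the 2-aryl group of the 2,3-cis unit.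

Step 12
Reactants: 15 the allyl silyl ether from step 11
Product: 16 the same trimer precursor with a 2,6-bis(benzyloxy)-3-[(E)-prop-1-enyl]-4-(triisopropylsilyloxy)phenyl group at C4 (4β) of the epicatechin unit
Conditions: RuClH(CO)(PPh3)3 (5 mol%), toluene, 80 °C
Reagents that add atoms: none
Why: Ruthenium hydride-catalysed alkene isomerisation (hydrometalation and β-hydride elimination) that moves the double bond into conjugation with the arene and stops at the more stable (E)-propenyl isomer.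

Step 13
Reactants: 16 the propenyl silyl ether from step 12
Product: 17 the same compound with a 2,6-bis(benzyloxy)-4-hydroxy-3-[(E)-prop-1-enyl]phenyl group (free phenol)
Conditions: Bu4NF (1.2 equiv), AcOH (1.2 equiv), THF, 0 °C
Reagents that add atoms: none
Why: Fluoride-induced cleavage of the aryl silyl ether under buffered conditions, to which benzyl ethers, the aryl bromide and the secondary alcohols are inert.

Step 14
Reactants: 18 3,4-bis(benzyloxy)benzaldehyde
Product: 19 ethyl (E)-3-[3,4-bis(benzyloxy)phenyl]prop-2-enoate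
Conditions: (EtO)2P(O)CH2CO2Et (1.2 equiv), NaH (1.2 equiv), THF, 0 °C → rt
Reagents that add atoms: triethyl phosphonoacetate CCOC(=O)CP(=O)(OCC)OCC
Why: Horner–Wadsworth–Emmons olefination, which gives the (E)-cinnamate.

Step 15
Reactants: 19 ethyl (E)-3-[3,4-bis(benzyloxy)phenyl]prop-2-enoate
Product: 20 (E)-3-[3,4-bis(benzyloxy)phenyl]prop-2-en-1-ol
Conditions: i-Bu2AlH (2.5 equiv), CH2Cl2, −78 → 0 °C; aqueous Rochelle salt
Reagents that add atoms: none
Why: 1,2-Reduction of the conjugated ester to the allylic alcohol without touching the double bond.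

Step 16
Reactants: 20 (E)-3-[3,4-bis(benzyloxy)phenyl]prop-2-en-1-ol
Product: 21 (E)-3-[3,4-bis(benzyloxy)phenyl]prop-2-en-1-yl methyl carbonate
Conditions: ClCO2Me (1.5 equiv), pyridine, CH2Cl2, 0 °C
Reagents that add atoms: methyl chloroformate COC(=O)Cl
Why: O-acylation of the primary allylic alcohol to the carbonate leaving group needed for allyl-iridium formation.

Step 17
Reactants: 17 the propenyl phenol from step 13; 21 (E)-3-[3,4-bis(benzyloxy)phenyl]prop-2-en-1-yl methyl carbonate (1.5 equiv)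
Product: 22 the trimer precursor with a 2,6-bis(benzyloxy)-4-{[(1S)-1-(3,4-bis(benzyloxy)phenyl)prop-2-en-1-yl]oxy}-3-[(E)-prop-1-enyl]phenyl group at C4 (4β) of the epicatechin unit
Conditions: LiN(SiMe3)2 (1.0 equiv), THF, −78 → 0 °C; then 21, [Ir(cod)Cl]2 (2 mol%), (Sa)-1,1'-binaphthalene-2,2'-diyl N,N-bis[(S)-1-phenylethyl]phosphoramidite (4 mol%), THF, rt → 50 °C
Reagents that add atoms: none
Why: Iridium-catalysed asymmetric allylic etherification in which the phenoxide (the only OH deprotonated by one equivalent of base) attacks the substituted terminus of the allyl-iridium complex, giving the branched ether whose new stereocentre (the future C2) is set by the ligand, the (Sa,Sc,Sc) enantiomer being expected to deliver the (S)-ether.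

Step 18
Reactants: 22 the diene from step 17
Product: 23 [8-bromo-5,7,3',4'-tetra-O-benzylcatechin]-(4α→8)-[5,7,3',4'-tetra-O-benzylepicatechin]-(4β→6)-[(2S)-5,7-bis(benzyloxy)-2-(3,4-bis(benzyloxy)phenyl)-2H-chromene]
Conditions: second-generation Grubbs catalyst RuCl2(=CHPh)(PCy3)(H2IMes) (10 mol%), CH2Cl2 (5 mM, degassed), 40 °C, dark; rapid filtration through neutral alumina
Reagents that add atoms: none
Why: Ring-closing olefin metathesis: the ruthenium alkylidene loads on the monosubstituted vinyl group of the allylic ether, adds across the neighbouring (E)-propenyl group in a [2+2] cycloaddition, and the ruthenacyclobutane collapses by retro-[2+2] to release propene and the C3=C4 double bond. The closest known reaction type is the metathesis of 2-alkenylphenyl allyl ethers to 2H-chromenes (flav-3-enes). The one ring closed is the six-membered pyran ring of the lower unit, formed by joining the two alkene carbons that end up inside the ring, its size fixed by the ortho relationship of O1 and C4a on the benzo ring. No stereocentre is created: C2, set in step 17, has no bond made or broken and should survive the neutral conditions at 40 °C in the dark, and C3 is set only in step 19 on the face of the new double bond anti to the 2-aryl group. The step needs ring closure over cross-metathesis, secured by high dilution and the short ortho tether, and it carries no 6-/8-ambiguity because the only propenyl group sits on the carbon ortho to O1 that was fixed in step 9, with the interflavan bond already para to O1. Benzyl ethers, free secondary alcohols and the aryl bromide are inert to the catalyst.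

Step 19
Reactants: 23 the flav-3-ene trimer from step 18
Product: 25 [8-bromo-5,7,3',4'-tetra-O-benzylcatechin]-(4α→8)-[5,7,3',4'-tetra-O-benzylepicatechin]-(4β→6)-[5,7,3',4'-tetra-O-benzylcatechin], via C3-alkylborane 24 (not isolated)
Conditions: BH3·THF (8 equiv), THF, 0 °C → rt; then 3 M NaOH, 30% H2O2, 0 °C
Reagents that add atoms: borane–tetrahydrofuran [BH3-][O+]1CCCC1 (boron only in 24); hydrogen peroxide OO (oxygen at C3 of 25)
Why: Hydroboration–oxidation, in which B–H adds syn to the styrene-type double bond on the face anti to the 2-aryl group with boron at C3 (distal to the electron-rich arene and next to the allylic oxygen), and oxidation with retention should give the 2,3-trans 3-OH of catechin.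

Step 20
Reactants: 25 the protected trimer from step 19
Product: 26 catechin-(4α→8)-epicatechin-(4β→6)-catechin (CNP0178679.1)
Conditions: H2 (1 atm), Pd(OH)2/C, Et3N (2 equiv), THF/MeOH/H2O, rt; filtration, lyophilisation
Reagents that add atoms: none
Why: Hydrogenolysis of the twelve benzyl ethers and of the C8 aryl bromide under buffered conditions (the amine traps HBr so that the acid-labile interflavan bonds are not cleaved), with no stereocentre affected.

**Compound list**

1 | (+)-catechin, (2R,3S) | Oc1cc(O)c2c(c1)O[C@H](c1ccc(O)c(O)c1)[C@@H](O)C2 | starting material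
2 | 5,7,3',4'-tetra-O-benzyl-(+)-catechin | c1ccccc1COc1cc(OCc3ccccc3)c2c(c1)O[C@H](c1ccc(OCc3ccccc3)c(OCc3ccccc3)c1)[C@@H](O)C2 | intermediate
3 | 8-bromo-5,7,3',4'-tetra-O-benzylcatechin | c1ccccc1COc1cc(OCc3ccccc3)c2c(c1Br)O[C@H](c1ccc(OCc3ccccc3)c(OCc3ccccc3)c1)[C@@H](O)C2 | intermediate
4 | 8-bromo-5,7,3',4'-tetra-O-benzyl-4β-(2-ethoxyethoxy)catechin (2,3-trans, 3,4-cis) | c1ccccc1COc1cc(OCc3ccccc3)c2c(c1Br)O[C@H](c1ccc(OCc3ccccc3)c(OCc3ccccc3)c1)[C@@H](O)[C@H]2OCCOCC | intermediate
5 | (−)-epicatechin, (2R,3R) | Oc1cc(O)c2c(c1)O[C@H](c1ccc(O)c(O)c1)[C@H](O)C2 | starting material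
6 | 5,7,3',4'-tetra-O-benzyl-(−)-epicatechin | c1ccccc1COc1cc(OCc3ccccc3)c2c(c1)O[C@H](c1ccc(OCc3ccccc3)c(OCc3ccccc3)c1)[C@H](O)C2 | intermediate
7 | 5,7,3',4'-tetra-O-benzyl-4β-(2-ethoxyethoxy)epicatechin (2,3-cis, 3,4-trans) | c1ccccc1COc1cc(OCc3ccccc3)c2c(c1)O[C@H](c1ccc(OCc3ccccc3)c(OCc3ccccc3)c1)[C@H](O)[C@H]2OCCOCC | intermediate
8 | 5,7,3',4'-tetra-O-benzyl-4β-[(2,6-dimethylphenyl)sulfanyl]epicatechin | c1ccccc1COc1cc(OCc3ccccc3)c2c(c1)O[C@H](c1ccc(OCc3ccccc3)c(OCc3ccccc3)c1)[C@H](O)[C@H]2Sc1c(C)cccc1C | intermediate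
9 | [8-bromo-5,7,3',4'-tetra-O-benzylcatechin]-(4α→8)-[5,7,3',4'-tetra-O-benzyl-4β-(2,6-dimethylphenylsulfanyl)epicatechin] | c1ccccc1COc1cc(OCc3ccccc3)c2c(c1Br)O[C@H](c1ccc(OCc3ccccc3)c(OCc3ccccc3)c1)[C@@H](O)[C@@H]2c1c(OCc3ccccc3)cc(OCc3ccccc3)c2c1O[C@H](c1ccc(OCc3ccccc3)c(OCc3ccccc3)c1)[C@H](O)[C@H]2Sc1c(C)cccc1C | intermediate
10 | 3,5-bis(benzyloxy)phenol | Oc1cc(OCc2ccccc2)cc(OCc2ccccc2)c1 | starting material
11 | 1-(allyloxy)-3,5-bis(benzyloxy)benzene | C=CCOc1cc(OCc2ccccc2)cc(OCc2ccccc2)c1 | intermediate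
12 | 6-allyl-3,5-bis(benzyloxy)cyclohexa-2,4-dien-1-one (racemic) | O=C1C=C(OCc2ccccc2)C=C(OCc2ccccc2)C1CC=C | intermediate (not isolated)
13 | 2-allyl-3,5-bis(benzyloxy)phenol | Oc1cc(OCc2ccccc2)cc(OCc2ccccc2)c1CC=C | intermediate
14 | [2-allyl-3,5-bis(benzyloxy)phenoxy]triisopropylsilane | CC(C)[Si](C(C)C)(C(C)C)Oc1cc(OCc2ccccc2)cc(OCc2ccccc2)c1CC=C | intermediate
15 | 9 with the sulfanyl group replaced (4β) by 3-allyl-2,6-bis(benzyloxy)-4-(triisopropylsilyloxy)phenyl | c1ccccc1COc1cc(OCc3ccccc3)c2c(c1Br)O[C@H](c1ccc(OCc3ccccc3)c(OCc3ccccc3)c1)[C@@H](O)[C@@H]2c1c(OCc3ccccc3)cc(OCc3ccccc3)c2c1O[C@H](c1ccc(OCc3ccccc3)c(OCc3ccccc3)c1)[C@H](O)[C@H]2c1c(OCc3ccccc3)cc(O[Si](C(C)C)(C(C)C)C(C)C)c(CC=C)c1OCc3ccccc3 | intermediate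
16 | as 15, with 2,6-bis(benzyloxy)-3-[(E)-prop-1-enyl]-4-(triisopropylsilyloxy)phenyl | c1ccccc1COc1cc(OCc3ccccc3)c2c(c1Br)O[C@H](c1ccc(OCc3ccccc3)c(OCc3ccccc3)c1)[C@@H](O)[C@@H]2c1c(OCc3ccccc3)cc(OCc3ccccc3)c2c1O[C@H](c1ccc(OCc3ccccc3)c(OCc3ccccc3)c1)[C@H](O)[C@H]2c1c(OCc3ccccc3)cc(O[Si](C(C)C)(C(C)C)C(C)C)c(/C=C/C)c1OCc3ccccc3 | intermediate
17 | as 16, with 2,6-bis(benzyloxy)-4-hydroxy-3-[(E)-prop-1-enyl]phenyl | c1ccccc1COc1cc(OCc3ccccc3)c2c(c1Br)O[C@H](c1ccc(OCc3ccccc3)c(OCc3ccccc3)c1)[C@@H](O)[C@@H]2c1c(OCc3ccccc3)cc(OCc3ccccc3)c2c1O[C@H](c1ccc(OCc3ccccc3)c(OCc3ccccc3)c1)[C@H](O)[C@H]2c1c(OCc3ccccc3)cc(O)c(/C=C/C)c1OCc3ccccc3 | intermediate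
18 | 3,4-bis(benzyloxy)benzaldehyde | O=Cc1ccc(OCc2ccccc2)c(OCc2ccccc2)c1 | starting material
19 | ethyl (E)-3-[3,4-bis(benzyloxy)phenyl]prop-2-enoate | CCOC(=O)/C=C/c1ccc(OCc2ccccc2)c(OCc2ccccc2)c1 | intermediate
20 | (E)-3-[3,4-bis(benzyloxy)phenyl]prop-2-en-1-ol | OC/C=C/c1ccc(OCc2ccccc2)c(OCc2ccccc2)c1 | intermediate
21 | (E)-3-[3,4-bis(benzyloxy)phenyl]prop-2-en-1-yl methyl carbonate | COC(=O)OC/C=C/c1ccc(OCc2ccccc2)c(OCc2ccccc2)c1 | intermediate
22 | as 17, with the phenol converted into its (1S)-1-[3,4-bis(benzyloxy)phenyl]prop-2-en-1-yl ether | c1ccccc1COc1cc(OCc3ccccc3)c2c(c1Br)O[C@H](c1ccc(OCc3ccccc3)c(OCc3ccccc3)c1)[C@@H](O)[C@@H]2c1c(OCc3ccccc3)cc(OCc3ccccc3)c2c1O[C@H](c1ccc(OCc3ccccc3)c(OCc3ccccc3)c1)[C@H](O)[C@H]2c1c(OCc3ccccc3)cc(O[C@@H](C=C)c4ccc(OCc3ccccc3)c(OCc3ccccc3)c4)c(/C=C/C)c1OCc3ccccc3 | intermediate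
23 | [8-bromo-tetra-O-benzylcatechin]-(4α→8)-[tetra-O-benzylepicatechin]-(4β→6)-[(2S)-5,7-bis(benzyloxy)-2-(3,4-bis(benzyloxy)phenyl)-2H-chromene] | c1ccccc1COc1cc(OCc3ccccc3)c2c(c1Br)O[C@H](c1ccc(OCc3ccccc3)c(OCc3ccccc3)c1)[C@@H](O)[C@@H]2c1c(OCc3ccccc3)cc(OCc3ccccc3)c2c1O[C@H](c1ccc(OCc3ccccc3)c(OCc3ccccc3)c1)[C@H](O)[C@H]2c1c(OCc3ccccc3)cc2c(c1OCc3ccccc3)C=C[C@@H](c1ccc(OCc3ccccc3)c(OCc3ccccc3)c1)O2 | intermediate
24 | C3-borane of the lower unit, 2,3-trans (drawn as the monoalkylborane with the hydroxyl groups shown free) | c1ccccc1COc1cc(OCc3ccccc3)c2c(c1Br)O[C@H](c1ccc(OCc3ccccc3)c(OCc3ccccc3)c1)[C@@H](O)[C@@H]2c1c(OCc3ccccc3)cc(OCc3ccccc3)c2c1O[C@H](c1ccc(OCc3ccccc3)c(OCc3ccccc3)c1)[C@H](O)[C@H]2c1c(OCc3ccccc3)cc2c(c1OCc3ccccc3)C[C@H](B)[C@@H](c1ccc(OCc3ccccc3)c(OCc3ccccc3)c1)O2 | intermediate (not isolated)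
25 | [8-bromo-5,7,3',4'-tetra-O-benzylcatechin]-(4α→8)-[5,7,3',4'-tetra-O-benzylepicatechin]-(4β→6)-[5,7,3',4'-tetra-O-benzylcatechin] | c1ccccc1COc1cc(OCc3ccccc3)c2c(c1Br)O[C@H](c1ccc(OCc3ccccc3)c(OCc3ccccc3)c1)[C@@H](O)[C@@H]2c1c(OCc3ccccc3)cc(OCc3ccccc3)c2c1O[C@H](c1ccc(OCc3ccccc3)c(OCc3ccccc3)c1)[C@H](O)[C@H]2c1c(OCc3ccccc3)cc2c(c1OCc3ccccc3)C[C@H](O)[C@@H](c1ccc(OCc3ccccc3)c(OCc3ccccc3)c1)O2 | intermediate
26 | catechin-(4α→8)-epicatechin-(4β→6)-catechin (CNP0178679.1) | Oc1cc(O)c2c(c1)O[C@H](c1ccc(O)c(O)c1)[C@@H](O)[C@@H]2c1c(O)cc(O)c2c1O[C@H](c1ccc(O)c(O)c1)[C@H](O)[C@H]2c1c(O)cc2c(c1O)C[C@H](O)[C@@H](c1ccc(O)c(O)c1)O2 | target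

**Step count and risks**

Total step count: 20 steps. Longest linear sequence: 11 steps (from 1 or from 5: three steps to 4 or 8, then steps 7, 11, 12, 13, 17, 18, 19 and 20).

The three steps most likely to fail:

Step 11. The dimeric C4 cation may be captured by arene 14 at its other free position (C6, next to the silyloxy group), or so slowly that it is lost to elimination or self-condensation. The fallback changes the order of assembly; it sets out from 7, 14 and 4 and comes back at 15. Arene 14, in large excess, is first condensed with the monomeric electrophile 7 (TMSOTf cat., CH2Cl2, −78 °C) to give 5,7,3',4'-tetra-O-benzyl-4β-[3-allyl-2,6-bis(benzyloxy)-4-(triisopropylsilyloxy)phenyl]epicatechin F1, where both partners are cheap and any regioisomer is removed on scale. The capped electrophile 4 is then condensed at C8 of F1 (BF3·OEt2, CH2Cl2, −78 → −30 °C), a conventional 4→8 bond formation, to give 15.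

Step 17. The allyl-iridium intermediate may be attacked at the unsubstituted terminus or by a ring carbon of the electron-rich phenoxide, or catalyst control over the new centre may be incomplete on this large chiral substrate. The fallback replaces catalyst control by a stereospecific substitution; it sets out from 18 and 17 and comes back at 22. Vinylmagnesium bromide is added to 18 (THF, −78 °C) to give racemic 1-[3,4-bis(benzyloxy)phenyl]prop-2-en-1-ol F2. The racemate is resolved by preparative chromatography on a chiral phase to (R)-1-[3,4-bis(benzyloxy)phenyl]prop-2-en-1-ol F3. Mitsunobu etherification of 17 with F3 (PPh3, diisopropyl azodicarboxylate, toluene, −40 → 0 °C) should then give 22 with inversion.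

Step 7. With a free 3-OH on the 2,3-trans electrophile, facial selectivity at the C4 cation may be poor, so that the 3,4-cis (4β) dimer forms beside the 4α one. The fallback uses neighbouring-group participation; it sets out from 4 (with 8) and comes back at 9. Compound 4 is acetylated (Ac2O, pyridine, DMAP, CH2Cl2) to 3-O-acetyl-8-bromo-5,7,3',4'-tetra-O-benzyl-4β-(2-ethoxyethoxy)catechin F4. Condensation of F4 with 8 (TMSOTf, CH2Cl2, −78 °C) proceeds through the bridged acetoxonium ion on the β face, so that C8 of 8 enters from the α face, giving [3-O-acetyl-8-bromo-5,7,3',4'-tetra-O-benzylcatechin]-(4α→8)-[5,7,3',4'-tetra-O-benzyl-4β-(2,6-dimethylphenylsulfanyl)epicatechin] F5. Methanolysis of the acetate (K2CO3 cat., MeOH/THF, rt) returns 9.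

**Further compounds**

F1 | step 11 | 5,7,3',4'-tetra-O-benzyl-4β-[3-allyl-2,6-bis(benzyloxy)-4-(triisopropylsilyloxy)phenyl]epicatechin | c1ccccc1COc1cc(OCc3ccccc3)c2c(c1)O[C@H](c1ccc(OCc3ccccc3)c(OCc3ccccc3)c1)[C@H](O)[C@H]2c1c(OCc3ccccc3)cc(O[Si](C(C)C)(C(C)C)C(C)C)c(CC=C)c1OCc3ccccc3
F2 | step 17 | racemic 1-[3,4-bis(benzyloxy)phenyl]prop-2-en-1-ol | OC(C=C)c1ccc(OCc2ccccc2)c(OCc2ccccc2)c1
F3 | step 17 | (R)-1-[3,4-bis(benzyloxy)phenyl]prop-2-en-1-ol | O[C@H](C=C)c1ccc(OCc2ccccc2)c(OCc2ccccc2)c1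
F4 | step 7 | 3-O-acetyl-8-bromo-5,7,3',4'-tetra-O-benzyl-4β-(2-ethoxyethoxy)catechin | c1ccccc1COc1cc(OCc3ccccc3)c2c(c1Br)O[C@H](c1ccc(OCc3ccccc3)c(OCc3ccccc3)c1)[C@@H](OC(C)=O)[C@H]2OCCOCC
F5 | step 7 | [3-O-acetyl-8-bromo-5,7,3',4'-tetra-O-benzylcatechin]-(4α→8)-[5,7,3',4'-tetra-O-benzyl-4β-(2,6-dimethylphenylsulfanyl)epicatechin] | c1ccccc1COc1cc(OCc3ccccc3)c2c(c1Br)O[C@H](c1ccc(OCc3ccccc3)c(OCc3ccccc3)c1)[C@@H](OC(C)=O)[C@@H]2c1c(OCc3ccccc3)cc(OCc3ccccc3)c2c1O[C@H](c1ccc(OCc3ccccc3)c(OCc3ccccc3)c1)[C@H](O)[C@H]2Sc1c(C)cccc1C
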